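**Retrosynthetic overview**

- Ring C (O1, C2, C3, C4, C4a, C8a) is opened at the O1–C2 bond. The target is the intramolecular oxa-Michael adduct of an achiral, protecting-group-free 2'-hydroxychalcone; a chalcone isomerase (EC 5.5.1.6) closes this ring last and sets C2 (S), the only stereocenter.
- Enabling feature: O1 is the ring A phenol oxygen ortho to the C4 acyl carbon, and C2 lies β to the C4 ketone. Ring A carries OH at C7 and H at C5, the 6'-deoxychalcone pattern that legume chalcone isomerases accept and whose uncatalysed cyclization is slow.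
- The chalcone is cut at its Cα=Cβ bond (C3–C2 of the flavanone) by Claisen–Schmidt condensation into 3-prenylresacetophenone (ring A) and 2,2-dimethyl-2H-chromene-6-carbaldehyde (ring B fused to pyran ring D).
- Both fragments come from a commercial phenol and the same reagent, 3-chloro-3-methylbut-1-yne: semihydrogenation and aromatic Claisen rearrangement place the prenyl group at C8; propargyl Claisen rearrangement and oxa-6π closure build the chromene.
- Ring order: benzene rings A and B are bought; pyran ring D of the chromene is closed in step 5; ring C is closed in step 7.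

Key step: step 7

Remark: the enzyme of step 7 is taken to be a recombinant legume chalcone isomerase (the class that accepts 6'-deoxychalcones), produced in Escherichia coli and used as a catalyst; C2 of the target is S, the configuration this enzyme class delivers.

**Step 1**
Reactants: 1 2,4-dihydroxyacetophenone; 2 3-chloro-3-methylbut-1-yne
Product: 3 1-[2-hydroxy-4-(2-methylbut-3-yn-2-yloxy)phenyl]ethanone
Conditions: K2CO3, KI (cat.), CuI (cat.), acetone, reflux
Reagents that add atoms: none
Why: Copper-assisted Williamson-type O-propargylation of a phenol with a tertiary propargylic chloride; the 2-OH is held in a hydrogen bond to the acetyl group, so only the free, more acidic 4-OH should be alkylated.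

**Step 2**
Reactants: 3 1-[2-hydroxy-4-(2-methylbut-3-yn-2-yloxy)phenyl]ethanone
Product: 4 1-[2-hydroxy-4-(2-methylbut-3-en-2-yloxy)phenyl]ethanone
Conditions: H2 (1 atm), Lindlar catalyst (Pd/CaCO3, Pb(OAc)2-poisoned), quinoline, EtOAc, rt
Reagents that add atoms: none
Why: Lindlar semihydrogenation should stop at the terminal alkene and leave the aryl ketone and the arene untouched.

**Step 3**
Reactants: 4 1-[2-hydroxy-4-(2-methylbut-3-en-2-yloxy)phenyl]ethanone
Product: 6 1-[2,4-dihydroxy-3-(3-methylbut-2-en-1-yl)phenyl]ethanone, via ortho-dienone 5 (not isolated)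
Conditions: N,N-diethylaniline, 140 °C, N2
Reagents that add atoms: none
Why: Aromatic Claisen rearrangement ([3,3]-sigmatropic shift) transposes the allyl unit, so the 1,1-dimethylallyl ether should deliver the linear prenyl group to C3, the ortho carbon between the two oxygens favoured by the bond fixation of the chelated 2-hydroxyacetophenone, and dienone 5 then tautomerizes to the phenol.

**Step 4**
Reactants: 7 4-hydroxybenzaldehyde; 2 3-chloro-3-methylbut-1-yne
Product: 8 4-(2-methylbut-3-yn-2-yloxy)benzaldehyde
Conditions: K2CO3, KI (cat.), CuI (cat.), acetone, reflux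
Reagents that add atoms: none
Why: The same copper-assisted Williamson-type O-propargylation as in step 1, here on a phenol with a single hydroxyl group.

**Step 5**
Reactants: 8 4-(2-methylbut-3-yn-2-yloxy)benzaldehyde
Product: 11 2,2-dimethyl-2H-chromene-6-carbaldehyde, via allenylphenol 9 (not isolated), via ortho-quinone methide 10 (not isolated)
Conditions: N,N-diethylaniline, 190 °C, N2
Reagents that add atoms: none
Why: Thermal propargyl Claisen rearrangement, enolization, 1,5-hydrogen shift and oxa-6π-electrocyclization form the standard cascade to 2,2-dimethyl-2H-chromenes; the two ortho positions of 8 are equivalent, so the aldehyde should end up at C6 of the chromene.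

**Step 6**
Reactants: 6 1-[2,4-dihydroxy-3-(3-methylbut-2-en-1-yl)phenyl]ethanone; 11 2,2-dimethyl-2H-chromene-6-carbaldehyde
Product: 13 (E)-1-[2,4-dihydroxy-3-(3-methylbut-2-en-1-yl)phenyl]-3-(2,2-dimethyl-2H-chromen-6-yl)prop-2-en-1-one, via aldol adduct 12 (not isolated)
Conditions: LiN(SiMe3)2 (4.5 equiv), THF, −78 °C to rt; then 1 M aq. HCl to pH 4, 0 °C; dark
Reagents that add atoms: none
Why: Claisen–Schmidt (crossed aldol) condensation: the trilithium salt of 6 (two phenoxides and the methyl ketone enolate) should add to the non-enolizable aldehyde 11, and the aldolate should eliminate by E1cB to the conjugated E-enone without any phenol protection.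

**Step 7**
Reactants: 13 (E)-1-[2,4-dihydroxy-3-(3-methylbut-2-en-1-yl)phenyl]-3-(2,2-dimethyl-2H-chromen-6-yl)prop-2-en-1-one
Product: 14 (2S)-7-hydroxy-2-(2,2-dimethyl-2H-chromen-6-yl)-8-(3-methylbut-2-en-1-yl)-2,3-dihydro-4H-chromen-4-one
Conditions: chalcone isomerase (recombinant legume enzyme, EC 5.5.1.6), KH2PO4/K2HPO4 buffer (50 mM, pH 7.5), 10% DMSO, 25 °C, N2, dark; EtOAc extraction at pH 6; unreacted 13 recovered and resubmitted
Reagents that add atoms: none
Why: Chalcone isomerase (chalcone–flavanone isomerase, EC 5.5.1.6, an intramolecular lyase) binds the enone of 13 in its cleft, where the ionized 2'-phenoxide adds to Cβ while an active-site water and tyrosine network stabilizes the enolate, which is then protonated at Cα. The closest known reaction is the same enzymatic cyclization of isoliquiritigenin (2',4,4'-trihydroxychalcone) to (2S)-liquiritigenin by the legume enzymes, the 6'-deoxychalcone substrate class to which 13 belongs. Ring C closes in the 6-endo-trig mode, as an intramolecular oxa-Michael addition that forms the O1–C2 bond. The new stereocenter C2 should be set as S by the enzyme alone, because the cleft presents only one face of Cβ to the phenoxide (catalyst control on an achiral substrate). The step needs the enzymatic rate to outrun the uncatalysed racemic cyclization, and the substrate secures this: with no 6'-hydroxyl the only possible nucleophile is the 2'-OH, which is hydrogen-bonded to the ketone and sluggish at pH 7.5 without the enzyme, while the 4'-OH cannot reach the enone. Neutral buffer should leave the prenyl group, the chromene and the base-labile C2 center untouched, so no protecting group has to be carried or removed.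

**Compound list**

1 | 2,4-dihydroxyacetophenone | CC(=O)c1ccc(O)cc1O | starting material
2 | 3-chloro-3-methylbut-1-yne | CC(C)(Cl)C#C | starting material
3 | 1-[2-hydroxy-4-(2-methylbut-3-yn-2-yloxy)phenyl]ethanone | CC(=O)c1ccc(OC(C)(C)C#C)cc1O | intermediate
4 | 1-[2-hydroxy-4-(2-methylbut-3-en-2-yloxy)phenyl]ethanone | CC(=O)c1ccc(OC(C)(C)C=C)cc1O | intermediate
5 | 4-acetyl-3-hydroxy-2-(3-methylbut-2-en-1-yl)cyclohexa-3,5-dien-1-one (ortho-dienone, racemic) | CC(=O)C1=C(O)C(CC=C(C)C)C(=O)C=C1 | intermediate
6 | 1-[2,4-dihydroxy-3-(3-methylbut-2-en-1-yl)phenyl]ethanone | CC(=O)c1ccc(O)c(CC=C(C)C)c1O | intermediate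
7 | 4-hydroxybenzaldehyde | O=Cc1ccc(O)cc1 | starting material
8 | 4-(2-methylbut-3-yn-2-yloxy)benzaldehyde | O=Cc1ccc(OC(C)(C)C#C)cc1 | intermediate
9 | 4-hydroxy-3-(3-methylbuta-1,2-dien-1-yl)benzaldehyde (allenylphenol) | O=Cc1ccc(O)c(C=C=C(C)C)c1 | intermediate
10 | 3-(3-methylbut-2-en-1-ylidene)-4-oxocyclohexa-1,5-diene-1-carbaldehyde (ortho-quinone methide) | O=CC1=CC(=CC=C(C)C)C(=O)C=C1 | intermediate
11 | 2,2-dimethyl-2H-chromene-6-carbaldehyde | CC1(C)C=Cc2cc(C=O)ccc2O1 | intermediate
12 | 1-[2,4-dihydroxy-3-(3-methylbut-2-en-1-yl)phenyl]-3-(2,2-dimethyl-2H-chromen-6-yl)-3-hydroxypropan-1-one (aldol adduct, racemic) | CC(C)=CCc1c(O)ccc(C(=O)CC(O)c2ccc3OC(C)(C)C=Cc3c2)c1O | intermediate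
13 | (E)-1-[2,4-dihydroxy-3-(3-methylbut-2-en-1-yl)phenyl]-3-(2,2-dimethyl-2H-chromen-6-yl)prop-2-en-1-one | CC(C)=CCc1c(O)ccc(C(=O)/C=C/c2ccc3OC(C)(C)C=Cc3c2)c1O | intermediate
14 | (2S)-7-hydroxy-2-(2,2-dimethyl-2H-chromen-6-yl)-8-(3-methylbut-2-en-1-yl)-2,3-dihydro-4H-chromen-4-one | CC(C)=CCc1c(O)ccc2c1O[C@H](c1ccc3c(c1)C=CC(C)(C)O3)CC2=O | target

**Step count and risks**

Total step count: 7. Longest linear sequence: 5 (steps 1, 2, 3, 6, 7).

Steps most likely to fail:

1. Step 7. The prenyl group next to the nucleophilic phenol or the bulky dimethylchromene ring may not fit the active-site cleft, so that turnover is slow or absent. The lipophilic substrate may also stay out of solution in buffer, and conversion may stop at the chalcone–flavanone equilibrium. Fallback, from 13 to 14: NaOAc in refluxing EtOH should equilibrate the chalcone with racemic 7-hydroxy-2-(2,2-dimethyl-2H-chromen-6-yl)-8-(3-methylbut-2-en-1-yl)-2,3-dihydro-4H-chromen-4-one F1. Preparative chromatography on a chiral stationary phase (amylose tris(3,5-dimethylphenylcarbamate), heptane/2-propanol) should then give 14. The (2R) enantiomer is returned to the NaOAc equilibration, where ring opening to 13 and reclosure racemize it, and is resolved again.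

2. Step 6. Enolization of the poorly soluble polylithiated ketone may be incomplete, the aldolate may revert by retro-aldol cleavage, or dehydration may stall. Fallback, from 6 to 13: MOMCl and K2CO3 in acetone at rt should cap only the free 4-OH (the 2-OH is chelated) and give 1-[2-hydroxy-4-(methoxymethoxy)-3-(3-methylbut-2-en-1-yl)phenyl]ethanone F2. Classical Claisen–Schmidt condensation of this ketone with 11 (KOH, EtOH/H2O, rt) should give (E)-1-[2-hydroxy-4-(methoxymethoxy)-3-(3-methylbut-2-en-1-yl)phenyl]-3-(2,2-dimethyl-2H-chromen-6-yl)prop-2-en-1-one F3. Brief treatment with 3 M aq. HCl in MeOH at rt should remove the MOM group and return the route to 13.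

3. Step 3. The allyl group may migrate in part to C5 instead of C3, or the tertiary allyl ether may fragment thermally back to the phenol. Fallback, from 1 to 6: direct C-prenylation of 1 with 1-bromo-3-methylbut-2-ene in aqueous KOH at rt, where the ambident phenoxide is alkylated preferentially at C3 between the two oxygens. Chromatographic removal of the 5-prenyl and O-prenyl isomers then returns the route to 6, replacing steps 1 to 3; no new compound is made on this path (F0).

**Further compounds**

F1 | step 7 | racemic 7-hydroxy-2-(2,2-dimethyl-2H-chromen-6-yl)-8-(3-methylbut-2-en-1-yl)-2,3-dihydro-4H-chromen-4-one | CC(C)=CCc1c(O)ccc2c1OC(c1ccc3c(c1)C=CC(C)(C)O3)CC2=O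
F2 | step 6 | 1-[2-hydroxy-4-(methoxymethoxy)-3-(3-methylbut-2-en-1-yl)phenyl]ethanone | CC(=O)c1ccc(OCOC)c(CC=C(C)C)c1O
F3 | step 6 | (E)-1-[2-hydroxy-4-(methoxymethoxy)-3-(3-methylbut-2-en-1-yl)phenyl]-3-(2,2-dimethyl-2H-chromen-6-yl)prop-2-en-1-one | CC(C)=CCc1c(OCOC)ccc(C(=O)/C=C/c2ccc3OC(C)(C)C=Cc3c2)c1O
F0 | step 3 | none | none
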